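**Retrosynthetic overview**
- The 10-membered ring is closed last, at C7–C8, by a radical allyl-transfer (SH2′) macrocyclisation: a C8 α-(tigloyloxy)alkyl radical (from the C8 aldehyde **16** and tigloyl iodide) adds to C7 of a 3-(ethylsulfonylmethyl)butenolide, and loss of EtSO2• unveils the α-methylene lactone.
- Ring order: the butenolide (lactone) ring is made first by RCM, then the carbocycle; the step sets C7 and C8 and installs the tiglate.
- The cross-conjugated dienone (C2–C3 and C3–C4) comes from a carbonylative Stille coupling of Z-vinyl iodide **8**, E-vinylstannane **14** and CO.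
- **8** comes from acrolein and propyne (asymmetric alkynylation sets C6; Red-Al/I2 sets the 4Z alkene). **14** comes from (S)-2-methylglycidol (C10) and vinylmagnesium bromide.

Assumption: germacrane numbering is used (C6 = lactone O–CH, C8 = tiglate O–CH, C10 = carbinol; target = 6R,7R,8R,10R, 1E,4Z, (E)-2-methylbut-2-enoate ester), and (S)-2-methylglycidol is bought enantiopure.

---

**Step 1**
Reactants: **1** 2-(bromomethyl)acrylic acid
Product: **2** 2-[(ethylsulfonyl)methyl]acrylic acid
Conditions: EtSO2Na (2.2 equiv), MeOH, reflux; then aq. HCl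
Reagents that add atoms: sodium ethanesulfinate, CCS(=O)[O-].[Na+]
Why: Sulfinate S-alkylation of the allylic bromide (SN2 and SN2′ give the same product); no stereocentre.

**Step 2**
Reactants: **3** acrolein; **4** propyne
Product: **5** (S)-hex-1-en-4-yn-3-ol
Conditions: propyne (3 equiv), Me2Zn (3 equiv), ProPhenol (10 mol%), Ph3P=O (20 mol%), toluene, 0 °C; then acrolein, 4 °C
Reagents that add atoms: none beyond **3** and **4**
Why: Trost Zn–ProPhenol enantioselective alkynylation of an enal (1,2-addition); the ligand enantiomer that delivers the (S)-carbinol is used (checked by Mosher ester), and this centre becomes C6.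

**Step 3**
Reactants: **5**
Product: **6** (S,Z)-5-iodohexa-1,4-dien-3-ol
Conditions: Red-Al, THF, 0 °C to rt; then I2, −78 °C
Reagents that add atoms: iodine, II
Why: Hydroxyl-directed trans-hydroalumination of the propargylic alcohol places Al on the distal carbon cis to the carbinol, and iodinolysis with retention gives the Z-vinyl iodide (future 4Z alkene); the vinyl group and C6 are untouched.

**Step 4**
Reactants: **6**; **2**
Product: **7** (S,Z)-5-iodohexa-1,4-dien-3-yl 2-[(ethylsulfonyl)methyl]acrylate
Conditions: EDC·HCl, DMAP (10 mol%), CH2Cl2, 0 °C to rt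
Reagents that add atoms: none beyond **2**
Why: Steglich esterification of the secondary alcohol; the C–O bond at C6 is not broken, so configuration is retained.

**Step 5**
Reactants: **7**
Product: **8** (S)-3-[(ethylsulfonyl)methyl]-5-[(Z)-2-iodoprop-1-en-1-yl]furan-2(5H)-one
Conditions: Hoveyda–Grubbs II (5 mol%), toluene, 80 °C
Reagents that add atoms: none
Why: Ring-closing metathesis between the terminal vinyl group and the 2-substituted acrylate forms the butenolide C7=C11; the trisubstituted vinyl iodide and the sulfone are inert to the Ru carbene.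

**Step 6**
Reactants: **9** (S)-2-methylglycidol; **10** vinylmagnesium bromide
Product: **11** (R)-2-methylpent-4-ene-1,2-diol
Conditions: vinylMgBr (3 equiv), CuI (10 mol%), THF, −30 to 0 °C
Reagents that add atoms: vinylmagnesium bromide, C=C[Mg]Br
Why: Cu-catalysed Grignard opening of the epoxide at the unsubstituted CH2 (SN2); the quaternary carbon (C10) is not touched, and the descriptor changes S to R only by CIP priority.

**Step 7**
Reactants: **11**
Product: **12** (R)-2-methyl-1,2-bis(triethylsilyloxy)pent-4-ene
Conditions: TESOTf (2.4 equiv), 2,6-lutidine, CH2Cl2, −78 to 0 °C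
Reagents that add atoms: triethylsilyl triflate, CC[Si](CC)(CC)OS(=O)(=O)C(F)(F)F
Why: Silylation of both hydroxyls (the triflate is needed for the tertiary one); the tertiary TES ether protects C10–OH through to the acyl iodide step.

**Step 8**
Reactants: **12**
Product: **13** (R)-2-methyl-2-(triethylsilyloxy)pent-4-enal
Conditions: (COCl)2 (4 equiv), DMSO (8 equiv), CH2Cl2, −78 to −40 °C; then Et3N
Reagents that add atoms: none
Why: Swern oxidation with selective in-situ cleavage of the primary TES ether gives the aldehyde directly; the tertiary TES ether survives and the α-centre is quaternary, so it cannot epimerise.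

**Step 9**
Reactants: **13**
Product: **14** tributyl[(1E,3R)-3-methyl-3-(triethylsilyloxy)hexa-1,5-dien-1-yl]stannane
Conditions: CrCl2 (8 equiv), Bu3SnCHBr2 (2 equiv), LiI (4 equiv), THF/DMF, rt, dark
Reagents that add atoms: (dibromomethyl)tributylstannane, BrC(Br)[Sn](CCCC)(CCCC)CCCC (supplies C2–H and SnBu3)
Why: Takai–Hodgson chromium(II) stannyl-olefination of the aldehyde, which is reliably E-selective via the gem-dichromium reagent; this fixes the 1E alkene.

**Step 10**
Reactants: **8**; **14**
Product: **15** (R)-3-[(ethylsulfonyl)methyl]-5-[(1Z,4E,6R)-2,6-dimethyl-3-oxo-6-(triethylsilyloxy)nona-1,4,8-trien-1-yl]furan-2(5H)-one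
Conditions: Pd2(dba)3·CHCl3 (5 mol%), AsPh3 (40 mol%), LiCl, CO (3 atm), NMP, 45 °C
Reagents that add atoms: carbon monoxide, [C-]#[O+] (becomes C3=O)
Why: Carbonylative Stille coupling (oxidative addition to the vinyl iodide, CO insertion, vinyl transfer from tin) gives the divinyl ketone with retention of both alkene geometries under neutral conditions; the allyl sulfone and lactone are poor partners for Pd(0) at this temperature.

**Step 11**
Reactants: **15**
Product: **16** (3R,4E,7Z)-8-{(2R)-4-[(ethylsulfonyl)methyl]-5-oxo-2,5-dihydrofuran-2-yl}-3,7-dimethyl-6-oxo-3-(triethylsilyloxy)octa-4,7-dienal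
Conditions: OsO4 (2 mol%), NaIO4 (4 equiv), 2,6-lutidine, dioxane/H2O 3:1, rt
Reagents that add atoms: osmium tetroxide, O=[Os](=O)(=O)=O, and sodium periodate, [Na+].[O-]I(=O)(=O)=O (aldehyde oxygen)
Why: Lemieux–Johnson cleavage; the isolated monosubstituted alkene is dihydroxylated far faster than the electron-poor enone and butenolide alkenes, giving the C8 aldehyde.

**Step 12 (key step)**
Reactants: **16**; **17** tigloyl chloride, (E)-2-methylbut-2-enoyl chloride
Product: **18** 10-O-triethylsilyl-eupaheliangolide A
Conditions: tigloyl iodide (1.2 equiv, from **17** + NaI, MeCN), 2,6-di-tert-butyl-4-methylpyridine (0.2 equiv), CH2Cl2, 0 °C, 20 min; then dilute to 1 mM, Mn2(CO)10 (0.6 equiv), blue LEDs, rt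
Reagents that add atoms: tigloyl chloride, C/C=C(\C)C(=O)Cl (used as tigloyl iodide, C/C=C(\C)C(=O)I)
Why: Proposed new method: the aldehyde and tigloyl iodide form the α-iodoalkyl tiglate, Mn(CO)5• abstracts iodine to give the nucleophilic C8 α-(acyloxy)alkyl radical, which can only close 10-exo onto C7 of the butenolide (4-exo/5-endo onto C1=C2 and 8-endo across the E-alkene onto C4=C5 are geometrically excluded), and the C11 adduct radical expels EtSO2• to give the exocyclic methylene; iodine transfer back to C8 is degenerate, so the uncyclised radical is stored as the iodide and not reduced. The closest known reactions are Mn2(CO)10/light generation of α-acyloxy radicals from aldehydes and acyl iodides, tin-free radical allylation with allyl ethyl sulfones, and radical macrocyclisation onto activated alkenes. C7 is set by attack anti to the C6 alkenyl group of the γ-substituted butenolide (6,7-trans); C8 is expected to be R from the transition state with H-8 over the lactone and the tether antiperiplanar to C6, which is a prediction from a hand model, not a precedent.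

**Step 13**
Reactants: **18**
Product: **19** eupaheliangolide A
Conditions: HF·pyridine, pyridine, THF, 0 °C to rt
Reagents that add atoms: none
Why: Fluoride/acid desilylation of the tertiary TES ether; the C10–O bond is not broken, and the esters, dienone and methylene lactone tolerate buffered HF.

---

**Compound list**
1 | 2-(bromomethyl)acrylic acid | C=C(CBr)C(=O)O | starting material
2 | 2-[(ethylsulfonyl)methyl]acrylic acid | C=C(CS(=O)(=O)CC)C(=O)O | intermediate
3 | acrolein | C=CC=O | starting material
4 | propyne | CC#C | starting material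
5 | (S)-hex-1-en-4-yn-3-ol | C=C[C@H](O)C#CC | intermediate
6 | (S,Z)-5-iodohexa-1,4-dien-3-ol | C=C[C@H](O)/C=C(/C)I | intermediate
7 | (S,Z)-5-iodohexa-1,4-dien-3-yl 2-[(ethylsulfonyl)methyl]acrylate | C=C[C@H](OC(=O)C(=C)CS(=O)(=O)CC)/C=C(/C)I | intermediate
8 | (S)-3-[(ethylsulfonyl)methyl]-5-[(Z)-2-iodoprop-1-enyl]furan-2(5H)-one | O=C1O[C@H](/C=C(/C)I)C=C1CS(=O)(=O)CC | intermediate
9 | (S)-2-methylglycidol | OC[C@@]1(C)CO1 | starting material
10 | vinylmagnesium bromide | C=C[Mg]Br | starting material
11 | (R)-2-methylpent-4-ene-1,2-diol | OC[C@](C)(O)CC=C | intermediate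
12 | (R)-2-methyl-1,2-bis(triethylsilyloxy)pent-4-ene | CC[Si](CC)(CC)OC[C@](C)(O[Si](CC)(CC)CC)CC=C | intermediate
13 | (R)-2-methyl-2-(triethylsilyloxy)pent-4-enal | O=C[C@](C)(O[Si](CC)(CC)CC)CC=C | intermediate
14 | tributyl[(1E,3R)-3-methyl-3-(triethylsilyloxy)hexa-1,5-dienyl]stannane | CCCC[Sn](CCCC)(CCCC)/C=C/[C@](C)(O[Si](CC)(CC)CC)CC=C | intermediate
15 | butenolide dienone with terminal alkene (6R,10R; 1E,4Z) | O=C1O[C@H](/C=C(/C)C(=O)/C=C/[C@](C)(O[Si](CC)(CC)CC)CC=C)C=C1CS(=O)(=O)CC | intermediate
16 | seco-aldehyde (C8 aldehyde; 6R,10R; 1E,4Z) | O=C1O[C@H](/C=C(/C)C(=O)/C=C/[C@](C)(O[Si](CC)(CC)CC)CC=O)C=C1CS(=O)(=O)CC | intermediate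
17 | tigloyl chloride | C/C=C(\C)C(=O)Cl | starting material
18 | 10-O-TES-eupaheliangolide A | C=C1C(=O)O[C@@H]2/C=C(/C)C(=O)/C=C/[C@](C)(O[Si](CC)(CC)CC)C[C@@H](OC(=O)/C(C)=C/C)[C@@H]12 | intermediate
19 | eupaheliangolide A | C=C1C(=O)O[C@@H]2/C=C(/C)C(=O)/C=C/[C@](C)(O)C[C@@H](OC(=O)/C(C)=C/C)[C@@H]12 | target

**Totals**
Total steps: 13. Longest linear sequence: 8 steps (Steps 2–5 then 10–13, or Steps 6–9 then 10–13).

**Three steps most likely to fail**
1. **Step 12.** Ring closure to the 10-membered ring may be inefficient, and the C8 configuration (and 6,7-trans versus cis fusion) is predicted only from a model. Fallback: form C7–C8 intermolecularly first, by Zn- or In-mediated allylation of a small C8 aldehyde fragment with the bromomethyl analogue of **8** (diastereomers separable, C8–OH then tigloylated), and move the ring closure to C3 by an intramolecular carbonylative Stille coupling.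
2. **Step 10.** The hindered Z-vinyl iodide may give direct (non-carbonylative) coupling, or Pd(0) may ionise the allyl sulfone or allylic lactone. Fallback: Ni/Cr (Nozaki–Hiyama–Kishi) addition of iodide **8** to the enal made from **13** by two-carbon Wittig homologation, then oxidation of the bis-allylic alcohol to the dienone.
3. **Step 5.** RCM onto the 2-(sulfonylmethyl)acrylate to give a trisubstituted butenolide may be sluggish. Fallback: esterify **6** with acryloyl chloride and close the unsubstituted butenolide (an easy disubstituted RCM), then install C13 by Morita–Baylis–Hillman hydroxymethylation with formaldehyde and convert CH2OH to CH2SO2Et (mesylate, then EtSO2Na).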